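You take over four flasks with the same amounts, 0.14 M of substrate and 0.182 M of partner; they differ in when each goes in.

| flask | substrate | partner | remark | time |
|---|---|---|---|---|
| theta | 0.14 M | 0.182 M | run made earlier |  |
| beta | 0.20 M | 0.182 M | run made earlier |  |
| eta | 0.31 M | 0.182 M | run made earlier |  |
| zeta | 0.14 M | 0.27 M | run made earlier |  |
| Saturday's | 0.14 M (in portions, 3, over 4.0 h) | 0.182 M | first portion at the start, last at 4.0 h | 6.0 h |
| Thursday's | 0.14 M (fed, over 4.0 h) | 0.182 M | all else is in the flask from the start; the feed brings no volume worth counting | 6.0 h |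
| Wednesday's | 0.14 M | 0.182 M | everything together at the start | 6.0 h |
| Sunday's | 0.14 M | 0.182 M (fed, over 4.0 h) | all else is in the flask from the start; the feed brings no volume worth counting | 6.0 h |

| run | time / h | target / % | homo product / % | substrate / % |
|---|---|---|---|---|
| theta | 0.417 | 1.3 | 0.1 | 78.0 |
| theta | 1.33 | 5.1 | 3.4 | 54.7 |
| theta | 2.00 | 7.5 | 5.0 | 45.9 |
| theta | 3.00 | 11.5 | 7.9 | 38.2 |
| theta | 5.00 | 10.9 | 12.7 | 28.8 |
| theta | 6.00 | 11.5 | 15.3 | 24.7 |
| beta | 0.333 | 0.6 | 0.6 | 81.9 |
| beta | 1.00 | 3.7 | 3.0 | 62.2 |
| beta | 1.50 | 6.8 | 3.9 | 53.7 |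
| beta | 2.50 | 9.9 | 8.5 | 41.1 |
| beta | 4.00 | 12.6 | 16.0 | 33.0 |
| beta | 5.00 | 12.5 | 19.1 | 28.4 |
| eta | 0.417 | 3.3 | 2.2 | 80.8 |
| eta | 0.667 | 3.2 | 1.7 | 70.7 |
| eta | 1.00 | 5.1 | 5.0 | 62.8 |
| eta | 2.00 | 6.9 | 9.7 | 46.7 |
| eta | 3.00 | 8.1 | 16.3 | 35.9 |
| eta | 5.00 | 9.6 | 27.6 | 29.0 |
| zeta | 1.00 | 4.2 | 1.7 | 63.1 |
| zeta | 2.00 | 10.8 | 4.1 | 43.5 |
| zeta | 3.00 | 14.3 | 5.1 | 33.9 |
| zeta | 4.00 | 13.8 | 8.4 | 26.7 |
| zeta | 5.00 | 14.7 | 8.6 | 25.0 |

(readings scatter by 1 percentage point)

- in percentages every species weighs as the substrate in it: one homo product counts as two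
- steps thought possible: target <-> isomer of the product; substrate <-> open intermediate; 2 open intermediate -> homo product; partner -> second intermediate; open intermediate + second intermediate <-> target

1. the best flask by share of target in target plus homo product; "all alike" if 1.5 percentage points covers them all (Saturday's / Thursday's / Wednesday's / Sunday's / all alike)
2. share of target in target plus homo product at the end, Saturday's
3. share of target in target plus homo product at the end, Thursday's
4. share of target in target plus homo product at the end, Wednesday's
5. share of target in target plus homo product at the end, Sunday's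

At 5.00 h, homo product per molar of substrate charged reads 0.907 M⁻¹ in theta, 0.955 M⁻¹ in beta and 0.890 M⁻¹ in eta, while target stays between 9.6% and 12.5%. So I read homo product as second order in [open intermediate], and target as roughly indifferent to the charge.

Theta at 6.00 h gives 9.50 M⁻¹ for homo product over target per molar of load, the load being the charge times the time mean of the squared fraction of it already added, with 0.182 M of partner in from the start and a run of 6.0 h. That mean is 0.556 for Thursday's and 0.519 for Saturday's.

When you come back, I expect a share of target, the selectivity, of 59.2% in Saturday's, 57.5% in Thursday's and 42.9% in Wednesday's. Saturday's leads by 1.7 percentage points, so leave the portions on schedule. Sunday's has the full load and late partner. With more partner, zeta read a lower homo product over target than theta at 5.00 h, 0.585 against 1.17, so I put Sunday's below Wednesday's.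

The forecast names Thursday's, with 52%, 54%, 43% and 39% for Saturday's, Thursday's, Wednesday's and Sunday's, holding that “Homo product grows as the square of open intermediate”.

The simulation names Saturday's, with 58.6%, 57.0%, 44.2% and 34.2% in that order.

    target ⇌ isomer of the product (K = 2.10, k = 0.00340 s⁻¹)
    substrate ⇌ open intermediate (K = 0.790, k = 1.90 × 10⁻⁴ s⁻¹)
    2 open intermediate → homo product (k = 5.50 × 10⁻⁴ M⁻¹ s⁻¹)
    partner → second intermediate (k = 8.30 × 10⁻⁴ s⁻¹)
    open intermediate + second intermediate ⇌ target (K = 4.70 M⁻¹, k = 0.00170 M⁻¹ s⁻¹)

In Saturday's, partner stood at 0% of its charge at 4.00 h, with second intermediate at 0.151 M and homo product at 2.85%. After the last portion, homo product reached 7.92% by 6.00 h, with open intermediate at 22.0%. Saturday's result gives back 9.73 M⁻¹ per molar of load. Sunday's own result, with its partner fed late, gives 13.8 M⁻¹ per molar of load, which for a neighbour of Sunday's charged with 0.084 M of substrate means a share of 46.3%; the simulation of that neighbour gives 47.7%.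

The data stem from a simulated flask for substances that don't exist, and the scatter is random.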